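The route rests on cutting the trans-fused decalin (ring A and ring B) across C5–C10 and C8–C9. One thermal intramolecular Diels–Alder reaction of an acyclic (S)-trienal closes both carbocycles: an (E)-enal (C9=C10, C11 aldehyde) is tethered through C1–C4 to a (Z)-configured C8 silyl dienol ether (C5=C6–C7=C8). The reaction sets the four contiguous stereocentres C5, C10, C9 and C8, two of them quaternary, under control of the C3 silyl ether. It exploits the fact that C8 carries oxygen and C9 a one-carbon branch (C11), the pattern left by a 1-silyloxydiene/enal cycloaddition. The oxocane, its epoxide and the C3 bromide follow afterwards.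

Key step: step 14

Remarks
- Numbering: atom labels C1–C15 refer to the position each carbon takes in the target (labdane-type: C1–C10 decalin, C4 gem-dimethyl, C10 angular methyl, C8 methyl and oxygen, side chain C11–C15 on C9, C13 methyl, oxygen bridging C8 and C15); α is the face opposite to the C10 methyl group. The target is (3S,5R,8R,9R,10S,13R,14S).
- Assumption: the promoter made from N-tosyl-D-valine is taken to give the (3S)-aldol, in line with the accepted facial model of this promoter class; the L-valine promoter would be used if the sense were opposite.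

Step 1
Reactants: 1 geranyl acetate
Product: 3 (2E)-3-methyl-6-oxohex-2-en-1-yl acetate, via secondary ozonide 2 (not isolated)
Conditions: O3 (1.0 equiv), pyridine, CH2Cl2, −78 °C; then Me2S, −78 °C to rt
Reagents that add atoms: ozone, [O-][O+]=O
Why: Regioselective ozonolysis with reductive work-up should cleave only the electron-rich isopropylidene alkene, since the other alkene is deactivated by its allylic acetate, and so unveils the aldehyde carbon that becomes C3.

Step 2
Reactants: 3 (2E)-3-methyl-6-oxohex-2-en-1-yl acetate; 4 methyl trimethylsilyl dimethylketene acetal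
Product: 5 methyl (3S,6E)-8-acetoxy-3-hydroxy-2,2,6-trimethyloct-6-enoate
Conditions: N-tosyl-D-valine, BH3·THF, CH2Cl2, 0 °C to rt; then 3 and 4, −78 °C; pH 7 buffer
Reagents that add atoms: none
Why: Enantioselective Mukaiyama aldol addition: the stoichiometric valine-derived oxazaborolidinone activates the aldehyde and shields one of its faces, so the ketene acetal should add to the other face, setting C3 as (S) and creating the C4 gem-dimethyl carbon with C5 as the ester.

Step 3
Reactants: 5 methyl (3S,6E)-8-acetoxy-3-hydroxy-2,2,6-trimethyloct-6-enoate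
Product: 6 methyl (3S,6E)-8-acetoxy-3-[(tert-butyldimethylsilyl)oxy]-2,2,6-trimethyloct-6-enoate
Conditions: t-BuMe2SiOTf, 2,6-lutidine, CH2Cl2, 0 °C
Reagents that add atoms: tert-butyldimethylsilyl triflate, CC(C)(C)[Si](C)(C)OS(=O)(=O)C(F)(F)F
Why: Silyl ether formation with the silyl triflate and a hindered base protects the neopentyl-type secondary C3–OH as the bulky group that later directs the cycloaddition.

Step 4
Reactants: 6 methyl (3S,6E)-8-acetoxy-3-[(tert-butyldimethylsilyl)oxy]-2,2,6-trimethyloct-6-enoate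
Product: 7 (2E,6S)-6-[(tert-butyldimethylsilyl)oxy]-3,7,7-trimethyloct-2-ene-1,8-diol
Conditions: i-Bu2AlH (excess), CH2Cl2, −78 to 0 °C; aq. potassium sodium tartrate
Reagents that add atoms: none
Why: Ester reduction by excess aluminium hydride converts the hindered methyl ester and the acetate into the C5 and C11 primary alcohols without touching the silyl ether or the alkene.

Step 5
Reactants: 7 (2E,6S)-6-[(tert-butyldimethylsilyl)oxy]-3,7,7-trimethyloct-2-ene-1,8-diol
Product: 8 (2E,6S)-6-[(tert-butyldimethylsilyl)oxy]-8-hydroxy-3,7,7-trimethyloct-2-en-1-yl pivalate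
Conditions: t-BuCOCl (1.05 equiv), pyridine, CH2Cl2, −20 to 0 °C
Reagents that add atoms: pivaloyl chloride, CC(C)(C)C(Cl)=O
Why: Sterically controlled acylation (esterification) should take place at the unhindered allylic C11–OH, because the C5–OH is neopentyl and flanked by the C3 silyl ether, and the pivalate withstands the coming basic and acidic steps.

Step 6
Reactants: 8 (2E,6S)-6-[(tert-butyldimethylsilyl)oxy]-8-hydroxy-3,7,7-trimethyloct-2-en-1-yl pivalate
Product: 9 (2E,6S)-6-[(tert-butyldimethylsilyl)oxy]-3,7,7-trimethyl-8-oxooct-2-en-1-yl pivalate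
Conditions: Dess–Martin periodinane, NaHCO3, CH2Cl2, 0 °C to rt
Reagents that add atoms: none
Why: Dess–Martin oxidation gives the non-enolisable C5 aldehyde under buffered conditions that spare the silyl ether, the pivalate and the C3 stereocentre.

Step 7
Reactants: 10 2-(2-bromoethyl)-2-methyl-1,3-dioxolane
Product: 11 5-{[2-(2-methyl-1,3-dioxolan-2-yl)ethyl]sulfanyl}-1-phenyl-1H-tetrazole
Conditions: 1-phenyl-1H-tetrazole-5-thiol, K2CO3, acetone, 50 °C
Reagents that add atoms: 1-phenyl-1H-tetrazole-5-thiol, Sc1nnnn1-c1ccccc1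
Why: SN2 thioetherification of the primary bromide by the thiolate installs the tetrazolyl sulfide, the ketal tolerating the mild base.

Step 8
Reactants: 11 5-{[2-(2-methyl-1,3-dioxolan-2-yl)ethyl]sulfanyl}-1-phenyl-1H-tetrazole
Product: 12 5-{[2-(2-methyl-1,3-dioxolan-2-yl)ethyl]sulfonyl}-1-phenyl-1H-tetrazole
Conditions: mCPBA (2.5 equiv), NaHCO3, CH2Cl2, 0 °C to rt
Reagents that add atoms: mCPBA, OOC(=O)c1cccc(Cl)c1
Why: Sulfide-to-sulfone oxidation with a buffered peracid gives the Julia–Kocienski reagent, the bicarbonate protecting the acid-labile dioxolane.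

Step 9
Reactants: 9 (2E,6S)-6-[(tert-butyldimethylsilyl)oxy]-3,7,7-trimethyl-8-oxooct-2-en-1-yl pivalate; 12 5-{[2-(2-methyl-1,3-dioxolan-2-yl)ethyl]sulfonyl}-1-phenyl-1H-tetrazole
Product: 13 (2E,6S,8E)-6-[(tert-butyldimethylsilyl)oxy]-3,7,7-trimethyl-10-(2-methyl-1,3-dioxolan-2-yl)deca-2,8-dien-1-yl pivalate
Conditions: 12, KN(SiMe3)2, DME, −60 °C; then 9, −60 °C to rt
Reagents that add atoms: none
Why: Julia–Kocienski olefination: addition of the metalated sulfone to the α-quaternary aldehyde, Smiles rearrangement and anti elimination should give the (E)-C5=C6 alkene, the outcome favoured by the potassium counter-ion in DME and the bulky aldehyde.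

Step 10
Reactants: 13 (2E,6S,8E)-6-[(tert-butyldimethylsilyl)oxy]-3,7,7-trimethyl-10-(2-methyl-1,3-dioxolan-2-yl)deca-2,8-dien-1-yl pivalate
Product: 14 (2E,6S,8E)-6-[(tert-butyldimethylsilyl)oxy]-3,7,7-trimethyl-11-oxododeca-2,8-dien-1-yl pivalate
Conditions: pyridinium p-toluenesulfonate, acetone/H2O, 45 °C
Reagents that add atoms: water, O
Why: Mild acid-catalysed ketal hydrolysis releases the C8 methyl ketone as the β,γ-unsaturated isomer, conditions weak enough to leave the silyl ether and pivalate in place and the C5=C6 alkene out of conjugation.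

Step 11
Reactants: 14 (2E,6S,8E)-6-[(tert-butyldimethylsilyl)oxy]-3,7,7-trimethyl-11-oxododeca-2,8-dien-1-yl pivalate
Product: 15 (2E,6S,8E,10Z)-6-[(tert-butyldimethylsilyl)oxy]-3,7,7-trimethyl-11-[(triethylsilyl)oxy]dodeca-2,8,10-trien-1-yl pivalate
Conditions: Et3SiOTf, Et3N, CH2Cl2, −78 to 0 °C
Reagents that add atoms: triethylsilyl triflate, CC[Si](CC)(CC)OS(=O)(=O)C(F)(F)F
Why: Soft enolisation (silyl triflate with amine base) should silylate towards the doubly activated C7 methylene to give the conjugated silyl dienol ether, with the (Z) C7=C8 geometry in which the C6 vinyl group lies cis to the silyloxy group and away from the C8 methyl group.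

Step 12
Reactants: 15 (2E,6S,8E,10Z)-6-[(tert-butyldimethylsilyl)oxy]-3,7,7-trimethyl-11-[(triethylsilyl)oxy]dodeca-2,8,10-trien-1-yl pivalate
Product: 16 (2E,6S,8E,10Z)-6-[(tert-butyldimethylsilyl)oxy]-3,7,7-trimethyl-11-[(triethylsilyl)oxy]dodeca-2,8,10-trien-1-ol
Conditions: i-Bu2AlH (2.5 equiv), CH2Cl2, −78 °C; aq. potassium sodium tartrate
Reagents that add atoms: none
Why: Reductive ester cleavage with the aluminium hydride at low temperature removes the pivalate under aprotic, non-basic conditions that silyl enol ethers and silyl ethers tolerate.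

Step 13
Reactants: 16 (2E,6S,8E,10Z)-6-[(tert-butyldimethylsilyl)oxy]-3,7,7-trimethyl-11-[(triethylsilyl)oxy]dodeca-2,8,10-trien-1-ol
Product: 17 (2E,6S,8E,10Z)-6-[(tert-butyldimethylsilyl)oxy]-3,7,7-trimethyl-11-[(triethylsilyl)oxy]dodeca-2,8,10-trienal
Conditions: MnO2 (activated, excess), CH2Cl2, rt
Reagents that add atoms: none
Why: Allylic alcohol oxidation with MnO2 is neutral and heterogeneous, so it should give the (E)-enal without isomerisation and without hydrolysing the silyl dienol ether.

Step 14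
Reactants: 17 (2E,6S,8E,10Z)-6-[(tert-butyldimethylsilyl)oxy]-3,7,7-trimethyl-11-[(triethylsilyl)oxy]dodeca-2,8,10-trienal
Product: 18 (1R,2R,4aR,6S,8aS)-6-[(tert-butyldimethylsilyl)oxy]-2,5,5,8a-tetramethyl-2-[(triethylsilyl)oxy]-1,2,4a,5,6,7,8,8a-octahydronaphthalene-1-carbaldehyde (trans-fused; labdane locants 3S,5R,8R,9R,10S, C6=C7 alkene)
Conditions: PhMe (0.01 M), BHT (cat.), sealed tube, 130 °C
Reagents that add atoms: none
Why: A concerted but asynchronous normal-demand [4+2] cycloaddition in which the HOMO of the 1-silyloxydiene (largest coefficient at C5) meets the LUMO of the enal (largest at C10), so that C5–C10 forms ahead of C8–C9; the closest known reaction type is the thermal intramolecular Diels–Alder reaction of 1,7,9-decatrienals to trans-fused octalins. Ring A closes as a six-membered carbocycle through the four-carbon C1–C4 tether folded as a chair, and ring B closes as the cyclohexene generated by the cycloaddition itself. The relative configuration of C10 and C9 is fixed by the (E)-enal (C10 methyl and formyl group cis), that of C8 by the (Z)-enol ether (methyl outside, silyloxy inside, so the C8 methyl ends syn to the formyl group), and the trans C5/C10 fusion by the aldehyde-endo transition state. The absolute sense is relayed from C3, whose bulky silyloxy group should sit equatorial on the chair tether. The step needs endo over exo selectivity and one diene face; the (E)-geometry with terminal activation and the folding enforced by the C4 gem-dimethyl group favour the endo chair, and the equatorial preference of the C3 substituent selects the face.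

Step 15
Reactants: 18 trans-octalin aldehyde
Product: 19 (1R,2R,4aR,6S,8aS)-6-[(tert-butyldimethylsilyl)oxy]-2,5,5,8a-tetramethyl-2-[(triethylsilyl)oxy]decahydronaphthalene-1-carbaldehyde (labdane locants 3S,5R,8R,9R,10S)
Conditions: H2 (1 atm), Pd/C, EtOAc, rt
Reagents that add atoms: none
Why: Heterogeneous catalytic hydrogenation saturates the cis-disubstituted C6=C7 alkene, the only alkene present, while the hindered aldehyde and both silyl ethers remain and no stereocentre is created.

Step 16
Reactants: 19 trans-decalin aldehyde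
Product: 20 (3S,5R,8R,9R,10S)-3-[(tert-butyldimethylsilyl)oxy]-8-[(triethylsilyl)oxy]-9-vinyl-4,4,8,10-tetramethyl-trans-decalin (C11=C12 vinyl group on C9)
Conditions: Ph3PCH3Br, KN(SiMe3)2, THF, 0 °C to rt
Reagents that add atoms: methyltriphenylphosphonium bromide, C[P+](c1ccccc1)(c1ccccc1)c1ccccc1.[Br-]
Why: Wittig methylenation converts the hindered C11 aldehyde into the C11=C12 vinyl group, fast carbonyl addition of the unstabilised ylide outrunning enolisation at C9, whose equatorial substituent is in any case the stable epimer.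

Step 17
Reactants: 20 9-vinyl decalin
Product: 22 (3S,5R,8R,9R,10S)-3-[(tert-butyldimethylsilyl)oxy]-8-[(triethylsilyl)oxy]-9-(3-methylbut-3-en-1-yl)-4,4,8,10-tetramethyl-trans-decalin, via B-alkyl-9-BBN borane 21 (not isolated)
Conditions: 9-BBN, THF, rt to 50 °C; then 2-bromopropene, Pd(dppf)Cl2 (cat.), aq. K3PO4, DMF, 45 °C
Reagents that add atoms: 2-bromopropene, CC(Br)=C; 9-BBN, [BH]1C2CCCC1CCC2 (retained in 21 only)
Why: Anti-Markovnikov hydroboration of the vinyl group with 9-BBN followed by B-alkyl Suzuki–Miyaura coupling with the alkenyl bromide forms the C12–C13 bond and delivers the 1,1-disubstituted alkene needed for ring closure.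

Step 18
Reactants: 22 bis-silyl ether with the 3-methylbut-3-enyl chain
Product: 23 (3S,5R,8R,9R,10S)-3-[(tert-butyldimethylsilyl)oxy]-9-(3-methylbut-3-en-1-yl)-4,4,8,10-tetramethyl-trans-decalin-8-ol (8α-OH)
Conditions: HF·pyridine, pyridine, THF, 0 °C to rt
Reagents that add atoms: none
Why: Selective desilylation: buffered HF should cleave the triethylsilyl ether far faster than the tert-butyldimethylsilyl ether, whose silicon is more shielded and which sits next to the C4 quaternary carbon, freeing the tertiary C8–OH.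

Step 19
Reactants: 23 tertiary C8 alcohol
Product: 24 (3S,5R,8R,9R,10S)-8-(allyloxy)-3-[(tert-butyldimethylsilyl)oxy]-9-(3-methylbut-3-en-1-yl)-4,4,8,10-tetramethyl-trans-decalin
Conditions: KH, allyl bromide, n-Bu4NI (cat.), THF, 0 °C to rt
Reagents that add atoms: allyl bromide, C=CCBr
Why: Williamson ether synthesis: the potassium alkoxide of the tertiary C8–OH is alkylated by the reactive allylic bromide, giving the C8–O–C15 bond with retention at C8 because the C–O bond of the carbinol is not touched.

Step 20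
Reactants: 24 C8 allyl ether
Product: 25 (3S,5R,8R,9R,10S,13Z)-3-[(tert-butyldimethylsilyl)oxy]-8,15-epoxylabd-13-ene (decalin trans-fused to the oxocene)
Conditions: second-generation Grubbs catalyst (H2IMes)(PCy3)Cl2Ru=CHPh (cat.), 1,4-benzoquinone (cat.), PhMe (0.002 M), 80 °C
Reagents that add atoms: none
Why: Ring-closing metathesis initiated at the allyl ether closes the eight-membered ring onto the 1,1-disubstituted alkene, helped by the gauche, trans-diequatorial disposition of the two chains on C8 and C9, and the ring size enforces the (Z) C13=C14 geometry.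

Step 21
Reactants: 25 silyl-protected oxocene
Product: 26 (3S,5R,8R,9R,10S,13Z)-8,15-epoxylabd-13-en-3-ol
Conditions: n-Bu4NF, THF, 60 °C
Reagents that add atoms: none
Why: Fluoride-mediated desilylation at elevated temperature removes the hindered C3 silyl ether, the dialkyl ether and the alkene being inert to fluoride.

Step 22
Reactants: 26 C3 alcohol
Product: 27 (5R,8R,9R,10S,13Z)-8,15-epoxylabd-13-en-3-one
Conditions: Dess–Martin periodinane, NaHCO3, CH2Cl2, rt
Reagents that add atoms: none
Why: Dess–Martin oxidation turns the C3 alcohol into the ketone, deliberately erasing the C3 stereocentre that has served its purpose in the cycloaddition.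

Step 23
Reactants: 27 C3 ketone
Product: 28 (5R,8R,9R,10S,13Z)-8,15-epoxylabda-2,13-dien-3-yl trifluoromethanesulfonate
Conditions: KN(SiMe3)2, THF, −78 °C; then PhNTf2, −78 to 0 °C
Reagents that add atoms: N-phenylbis(trifluoromethanesulfonimide), O=S(=O)(N(c1ccccc1)S(=O)(=O)C(F)(F)F)C(F)(F)F
Why: Enolate O-triflation: the ketone can enolise only towards C2 because C4 is quaternary, so the potassium enolate and the triflimide should give a single enol triflate.

Step 24
Reactants: 28 enol triflate
Product: 29 (5R,8R,9R,10S,13Z)-3-bromo-8,15-epoxylabda-2,13-diene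
Conditions: Ni(cod)2 (cat.), LiBr, DMA/THF, rt
Reagents that add atoms: lithium bromide, [Li+].[Br-]
Why: Nickel-catalysed halogenation of an enol triflate (oxidative addition of zerovalent nickel to the C–O bond, triflate–bromide exchange, C–Br reductive elimination) converts the triflate into the alkenyl bromide at room temperature without touching the ring alkene.

Step 25
Reactants: 29 alkenyl bromide
Product: 30 (5R,8R,9R,10S,13R,14S)-3-bromo-8,15:13,14-diepoxylabd-2-ene
Conditions: mCPBA, NaHCO3, CH2Cl2, 0 °C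
Reagents that add atoms: mCPBA, OOC(=O)c1cccc(Cl)c1
Why: Prilezhaev epoxidation: the peracid should react only with the electron-rich trisubstituted C13=C14 alkene and not with the electron-poor alkenyl bromide, and attack on the exposed face of the oxocene, which hangs below the α face of ring B with its inner face blocked by the axial C9–H, should set C13 as (R) and C14 as (S).

Step 26
Reactants: 30 epoxy alkenyl bromide
Product: 31 (3S,5R,8R,9R,10S,13R,14S)-3-bromo-8,15:13,14-diepoxylabdane (target)
Conditions: Co(acac)2, t-BuOOH, Et3SiH, 1,4-cyclohexadiene, n-PrOH, rt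
Reagents that add atoms: none
Why: Hydrogen-atom-transfer hydrogenation of an alkenyl halide: the cobalt hydride transfers H to C2, and the resulting α-bromo C3 radical should take its hydrogen from 1,4-cyclohexadiene on the axial α face, away from the C4β and C10β methyl groups, leaving bromine equatorial and C3 as (S) while the C–Br bond, the epoxide and the ether survive.

Compound list
1 | geranyl acetate, (2E)-3,7-dimethylocta-2,6-dien-1-yl acetate | CC(C)=CCC/C(C)=C/COC(C)=O | starting material
2 | secondary ozonide, (2E)-5-(5,5-dimethyl-1,2,4-trioxolan-3-yl)-3-methylpent-2-en-1-yl acetate | CC(=O)OC/C=C(\C)CCC1OOC(C)(C)O1 | intermediate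
3 | (2E)-3-methyl-6-oxohex-2-en-1-yl acetate | CC(=O)OC/C=C(\C)CCC=O | intermediate
4 | methyl trimethylsilyl dimethylketene acetal | COC(O[Si](C)(C)C)=C(C)C | starting material
5 | methyl (3S,6E)-8-acetoxy-3-hydroxy-2,2,6-trimethyloct-6-enoate | COC(=O)C(C)(C)[C@@H](O)CC/C(C)=C/COC(C)=O | intermediate
6 | methyl (3S,6E)-8-acetoxy-3-[(tert-butyldimethylsilyl)oxy]-2,2,6-trimethyloct-6-enoate | COC(=O)C(C)(C)[C@@H](O[Si](C)(C)C(C)(C)C)CC/C(C)=C/COC(C)=O | intermediate
7 | (2E,6S)-6-[(tert-butyldimethylsilyl)oxy]-3,7,7-trimethyloct-2-ene-1,8-diol | OCC(C)(C)[C@@H](O[Si](C)(C)C(C)(C)C)CC/C(C)=C/CO | intermediate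
8 | (2E,6S)-6-[(tert-butyldimethylsilyl)oxy]-8-hydroxy-3,7,7-trimethyloct-2-en-1-yl pivalate | OCC(C)(C)[C@@H](O[Si](C)(C)C(C)(C)C)CC/C(C)=C/COC(=O)C(C)(C)C | intermediate
9 | (2E,6S)-6-[(tert-butyldimethylsilyl)oxy]-3,7,7-trimethyl-8-oxooct-2-en-1-yl pivalate | O=CC(C)(C)[C@@H](O[Si](C)(C)C(C)(C)C)CC/C(C)=C/COC(=O)C(C)(C)C | intermediate
10 | 2-(2-bromoethyl)-2-methyl-1,3-dioxolane | CC1(CCBr)OCCO1 | starting material
11 | 5-{[2-(2-methyl-1,3-dioxolan-2-yl)ethyl]sulfanyl}-1-phenyl-1H-tetrazole | CC1(CCSc2nnnn2-c2ccccc2)OCCO1 | intermediate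
12 | 5-{[2-(2-methyl-1,3-dioxolan-2-yl)ethyl]sulfonyl}-1-phenyl-1H-tetrazole | CC1(CCS(=O)(=O)c2nnnn2-c2ccccc2)OCCO1 | intermediate
13 | (2E,6S,8E)-6-[(tert-butyldimethylsilyl)oxy]-3,7,7-trimethyl-10-(2-methyl-1,3-dioxolan-2-yl)deca-2,8-dien-1-yl pivalate | CC1(OCCO1)C/C=C/C(C)(C)[C@@H](O[Si](C)(C)C(C)(C)C)CC/C(C)=C/COC(=O)C(C)(C)C | intermediate
14 | (2E,6S,8E)-6-[(tert-butyldimethylsilyl)oxy]-3,7,7-trimethyl-11-oxododeca-2,8-dien-1-yl pivalate | CC(=O)C/C=C/C(C)(C)[C@@H](O[Si](C)(C)C(C)(C)C)CC/C(C)=C/COC(=O)C(C)(C)C | intermediate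
15 | (2E,6S,8E,10Z)-6-[(tert-butyldimethylsilyl)oxy]-3,7,7-trimethyl-11-[(triethylsilyl)oxy]dodeca-2,8,10-trien-1-yl pivalate | C/C(O[Si](CC)(CC)CC)=C/C=C/C(C)(C)[C@@H](O[Si](C)(C)C(C)(C)C)CC/C(C)=C/COC(=O)C(C)(C)C | intermediate
16 | (2E,6S,8E,10Z)-6-[(tert-butyldimethylsilyl)oxy]-3,7,7-trimethyl-11-[(triethylsilyl)oxy]dodeca-2,8,10-trien-1-ol | C/C(O[Si](CC)(CC)CC)=C/C=C/C(C)(C)[C@@H](O[Si](C)(C)C(C)(C)C)CC/C(C)=C/CO | intermediate
17 | (2E,6S,8E,10Z)-6-[(tert-butyldimethylsilyl)oxy]-3,7,7-trimethyl-11-[(triethylsilyl)oxy]dodeca-2,8,10-trienal | O=C/C=C(\C)CC[C@H](O[Si](C)(C)C(C)(C)C)C(C)(C)/C=C/C=C(/C)O[Si](CC)(CC)CC | intermediate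
18 | (1R,2R,4aR,6S,8aS)-6-[(tert-butyldimethylsilyl)oxy]-2,5,5,8a-tetramethyl-2-[(triethylsilyl)oxy]-1,2,4a,5,6,7,8,8a-octahydronaphthalene-1-carbaldehyde | CC1(C)[C@@H](O[Si](C)(C)C(C)(C)C)CC[C@]2(C)[C@@H](C=O)[C@](C)(O[Si](CC)(CC)CC)C=C[C@@H]12 | intermediate
19 | (1R,2R,4aR,6S,8aS)-6-[(tert-butyldimethylsilyl)oxy]-2,5,5,8a-tetramethyl-2-[(triethylsilyl)oxy]decahydronaphthalene-1-carbaldehyde | CC1(C)[C@@H](O[Si](C)(C)C(C)(C)C)CC[C@]2(C)[C@@H](C=O)[C@](C)(O[Si](CC)(CC)CC)CC[C@@H]12 | intermediate
20 | (3S,5R,8R,9R,10S)-3-[(tert-butyldimethylsilyl)oxy]-8-[(triethylsilyl)oxy]-9-vinyl-4,4,8,10-tetramethyl-trans-decalin | CC1(C)[C@@H](O[Si](C)(C)C(C)(C)C)CC[C@]2(C)[C@@H](C=C)[C@](C)(O[Si](CC)(CC)CC)CC[C@@H]12 | intermediate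
21 | B-alkyl-9-BBN borane of 20 (C9–CH2CH2–B) | CC1(C)[C@@H](O[Si](C)(C)C(C)(C)C)CC[C@]2(C)[C@@H](CCB3C4CCCC3CCC4)[C@](C)(O[Si](CC)(CC)CC)CC[C@@H]12 | intermediate
22 | (3S,5R,8R,9R,10S)-3-[(tert-butyldimethylsilyl)oxy]-8-[(triethylsilyl)oxy]-9-(3-methylbut-3-en-1-yl)-4,4,8,10-tetramethyl-trans-decalin | CC1(C)[C@@H](O[Si](C)(C)C(C)(C)C)CC[C@]2(C)[C@@H](CCC(C)=C)[C@](C)(O[Si](CC)(CC)CC)CC[C@@H]12 | intermediate
23 | (3S,5R,8R,9R,10S)-3-[(tert-butyldimethylsilyl)oxy]-9-(3-methylbut-3-en-1-yl)-4,4,8,10-tetramethyl-trans-decalin-8-ol | CC1(C)[C@@H](O[Si](C)(C)C(C)(C)C)CC[C@]2(C)[C@@H](CCC(C)=C)[C@](C)(O)CC[C@@H]12 | intermediate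
24 | (3S,5R,8R,9R,10S)-8-(allyloxy)-3-[(tert-butyldimethylsilyl)oxy]-9-(3-methylbut-3-en-1-yl)-4,4,8,10-tetramethyl-trans-decalin | CC1(C)[C@@H](O[Si](C)(C)C(C)(C)C)CC[C@]2(C)[C@@H](CCC(C)=C)[C@](C)(OCC=C)CC[C@@H]12 | intermediate
25 | (3S,5R,8R,9R,10S,13Z)-3-[(tert-butyldimethylsilyl)oxy]-8,15-epoxylabd-13-ene | CC1(C)[C@@H](O[Si](C)(C)C(C)(C)C)CC[C@]2(C)[C@H]3CC/C(C)=C\CO[C@]3(C)CC[C@@H]12 | intermediate
26 | (3S,5R,8R,9R,10S,13Z)-8,15-epoxylabd-13-en-3-ol | CC1(C)[C@@H](O)CC[C@]2(C)[C@H]3CC/C(C)=C\CO[C@]3(C)CC[C@@H]12 | intermediate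
27 | (5R,8R,9R,10S,13Z)-8,15-epoxylabd-13-en-3-one | CC1(C)C(=O)CC[C@]2(C)[C@H]3CC/C(C)=C\CO[C@]3(C)CC[C@@H]12 | intermediate
28 | (5R,8R,9R,10S,13Z)-8,15-epoxylabda-2,13-dien-3-yl trifluoromethanesulfonate | CC1(C)C(OS(=O)(=O)C(F)(F)F)=CC[C@]2(C)[C@H]3CC/C(C)=C\CO[C@]3(C)CC[C@@H]12 | intermediate
29 | (5R,8R,9R,10S,13Z)-3-bromo-8,15-epoxylabda-2,13-diene | CC1(C)C(Br)=CC[C@]2(C)[C@H]3CC/C(C)=C\CO[C@]3(C)CC[C@@H]12 | intermediate
30 | (5R,8R,9R,10S,13R,14S)-3-bromo-8,15:13,14-diepoxylabd-2-ene | CC1(C)C(Br)=CC[C@]2(C)[C@H]3CC[C@@]4(C)O[C@H]4CO[C@]3(C)CC[C@@H]12 | intermediate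
31 | (3S,5R,8R,9R,10S,13R,14S)-3-bromo-8,15:13,14-diepoxylabdane | CC1(C)[C@@H](Br)CC[C@]2(C)[C@H]3CC[C@@]4(C)O[C@H]4CO[C@]3(C)CC[C@@H]12 | target

Total step count: 26 steps.
Longest linear sequence: 24 steps (steps 1–6 and 9–26, from geranyl acetate); the sulfone branch (steps 7 and 8) joins at step 9.

Steps most likely to fail

1. Step 14 (intramolecular Diels–Alder). The two bonds form between fully substituted or neopentyl carbons, so the cyclisation may be too slow and leave time for silyl migration or decomposition of the dienol ether. Folding through the exo transition state (cis fusion), or with the C3 silyloxy group axial (other diene face), may also compete. The fallback sets out from 17 and comes back at 18. It replaces the concerted thermal closure by a stepwise ionic annulation at low temperature: Me2AlCl in CH2Cl2 at −78 °C complexes the aldehyde, a vinylogous Mukaiyama–Michael addition joins C5 to C10, and the resulting aluminium enolate at C9 closes onto the silyloxocarbenium carbon C8 in an aldol-type step. The same chair-folded tether should again lead to the trans-fused adduct. No new compound is made on this path (entry F0).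

2. Step 20 (ring-closing metathesis). Closure of an eight-membered ring onto a 1,1-disubstituted alkene may lose to intermolecular metathesis, or the allyl ether may isomerise to an enol ether before cyclisation. The fallback closes the ring at C12–C13 instead and sets out from 20. Buffered HF·pyridine removes the triethylsilyl group to give the vinyl alcohol F1. Separately, but-2-yn-1-ol is reduced with NaAlH2(OCH2CH2OMe)2 and quenched with iodine to give (Z)-3-iodobut-2-en-1-ol F2, which PBr3 converts into (Z)-1-bromo-3-iodobut-2-ene F3. Williamson etherification of F1 with F3 (KH, THF) gives the iodoalkenyl ether F4. Hydroboration of its vinyl group with 9-BBN gives the B-alkyl borane F5 (not isolated). Intramolecular B-alkyl Suzuki–Miyaura coupling (Pd(dppf)Cl2, AsPh3, Cs2CO3, DMF/THF/H2O, high dilution) then forms C12–C13 with retention of the (Z) geometry and comes back at 25.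

3. Step 25 (epoxidation). The oxocene is flexible, so facial selectivity of the peracid may be poor or reversed. The fallback sets out from 29 and delivers oxygen to the opposite face in two steps. NBS in aqueous THF forms the bromonium ion on the face the peracid prefers, and water opens it at the tertiary C13 from the other face to give the (13R,14R)-bromohydrin F6. K2CO3 in methanol then closes the epoxide with inversion at C14 and comes back at 30.

Further compounds
F0 | step 14 | none | none
F1 | step 20 | (3S,5R,8R,9R,10S)-3-[(tert-butyldimethylsilyl)oxy]-9-vinyl-4,4,8,10-tetramethyl-trans-decalin-8-ol | CC1(C)[C@@H](O[Si](C)(C)C(C)(C)C)CC[C@]2(C)[C@@H](C=C)[C@](C)(O)CC[C@@H]12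
F2 | step 20 | (Z)-3-iodobut-2-en-1-ol | C/C(I)=C/CO
F3 | step 20 | (Z)-1-bromo-3-iodobut-2-ene | C/C(I)=C/CBr
F4 | step 20 | (3S,5R,8R,9R,10S)-3-[(tert-butyldimethylsilyl)oxy]-8-{[(2Z)-3-iodobut-2-en-1-yl]oxy}-9-vinyl-4,4,8,10-tetramethyl-trans-decalin | CC1(C)[C@@H](O[Si](C)(C)C(C)(C)C)CC[C@]2(C)[C@@H](C=C)[C@](C)(OC/C=C(/C)I)CC[C@@H]12
F5 | step 20 | B-alkyl-9-BBN borane of F4 (C9–CH2CH2–B) | CC1(C)[C@@H](O[Si](C)(C)C(C)(C)C)CC[C@]2(C)[C@@H](CCB3C4CCCC3CCC4)[C@](C)(OC/C=C(/C)I)CC[C@@H]12
F6 | step 25 | (5R,8R,9R,10S,13R,14R)-3,14-dibromo-8,15-epoxylabd-2-en-13-ol | CC1(C)C(Br)=CC[C@]2(C)[C@H]3CC[C@@](C)(O)[C@H](Br)CO[C@]3(C)CC[C@@H]12
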